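**Retrosynthetic overview**

- The route rests on ring A: a benzene with all six carbons substituted (C1 butanoyl, C2 OH, C3 CH3, C4 OCH3, C5 CH2 to ring B, C6 OH), so alternating O and C substituents with differently capped oxygens.
- Last disconnections: the C1–butanoyl bond (Friedel–Crafts acylation) and the O–CH3 bonds at C6 and on ring B (BCl3).
- Ring A is formed last, by benzannulation of a 3-methoxycyclobutenone carrying the ring B arm on C2 with 1-methoxypropyne: C2–C3 and C4–C5 arise in a [2+2] step and C1–C2 closes by 6π electrocyclisation.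
- The cyclobutenone comes from an alkylketene and ethoxyacetylene; that cycloaddition puts the arm on C4, so an acid-catalysed enol-ether transposition in methanol moves it to C2.
- Ring B is made first: dearomatising gem-dimethylation of phloroacetophenone, Michael addition to tert-butyl acrylate, O-methylation.

Key step: step 8

Assumption: exhaustive O-methylation of the ring B triketone is taken to give the 2,4-dimethoxy bis(enol ether) drawn; a regioisomeric bis(enol ether) would serve equally, since every ring B O-methyl group is removed in step 10.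

**Route**

Step 1
Reactants: 1 1-(2,4,6-trihydroxyphenyl)ethanone
Product: 3 2-acetyl-3,5-dihydroxy-4,4-dimethylcyclohexa-2,5-dien-1-one (acetylfilicinic acid), via monomethyl phenol 2 (not isolated)
Conditions: MeI (2.2 equiv), NaOMe (3 equiv), MeOH, 0 °C → rt
Reagents that add atoms: iodomethane, CI
Why: Dearomatising C-methylation of the phloroglucinol phenoxide, in which the second methyl should enter the already methylated carbon to give the non-aromatic β-triketone, the under- and over-methylated by-products being removed by crystallisation or chromatography.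

Step 2
Reactants: 3 acetylfilicinic acid; 4 tert-butyl acrylate
Product: 5 tert-butyl 3-(5-acetyl-2,4-dihydroxy-3,3-dimethyl-6-oxocyclohexa-1,4-dien-1-yl)propanoate
Conditions: DBU (2.5 equiv), 4 (2 equiv), MeCN, 40 °C; acidic work-up
Reagents that add atoms: none
Why: Michael addition, in which the dianion of the cyclic β-triketone should react as a soft carbon nucleophile at its only unsubstituted ring carbon, while any O-adduct reverts and the C-adduct accumulates.

Step 3
Reactants: 5 the dihydroxy ester
Product: 6 tert-butyl 3-(5-acetyl-2,4-dimethoxy-3,3-dimethyl-6-oxocyclohexa-1,4-dien-1-yl)propanoate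
Conditions: TMSCHN2 (3 equiv), PhMe/MeOH, 0 °C → rt
Reagents that add atoms: trimethylsilyldiazomethane, C[Si](C)(C)C=[N+]=[N-]
Why: O-Methylation of the two strongly acidic enols by diazomethane released in situ should cap ring B as its bis(methyl enol ether) without touching the ester, so that no acidic OH is left to quench the ketenes of steps 5 and 8.

Step 4
Reactants: 6 the bis(enol ether) ester
Product: 7 3-(5-acetyl-2,4-dimethoxy-3,3-dimethyl-6-oxocyclohexa-1,4-dien-1-yl)propanoic acid
Conditions: TFA, CH2Cl2 (anhydrous), 0 °C → rt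
Reagents that add atoms: none
Why: Acidolysis of the tert-butyl ester with loss of isobutene, run without water so that the vinylogous methyl esters have nothing to hydrolyse them.

Step 5
Reactants: 7 the propanoic acid; 8 ethoxyacetylene
Product: 11 4-[(5-acetyl-2,4-dimethoxy-3,3-dimethyl-6-oxocyclohexa-1,4-dien-1-yl)methyl]-3-ethoxycyclobut-2-en-1-one (racemic), via acid chloride 9 (not isolated), via alkylketene 10 (not isolated)
Conditions: 1-chloro-N,N,2-trimethylprop-1-en-1-amine, CH2Cl2, 0 °C → rt; then added slowly to 8 (5 equiv), Et3N (1.5 equiv), CH2Cl2, rt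
Reagents that add atoms: none
Why: Ketene–ynol ether [2+2] cycloaddition, in which the acid chloride is made under neutral conditions, Et3N dehydrochlorinates it to the monoalkylketene and excess ethoxyacetylene traps it with its unsubstituted carbon bonding to the ketene carbonyl carbon, so the arm ends on the sp3 carbon C4 as a racemic stereocentre that step 6 erases.

Step 6
Reactants: 11 the 4-substituted 3-ethoxycyclobutenone
Product: 13 2-[(5-acetyl-2,4-dimethoxy-3,3-dimethyl-6-oxocyclohexa-1,4-dien-1-yl)methyl]-3-methoxycyclobut-2-en-1-one, via dimethoxy ketal 12 (not isolated)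
Conditions: CSA (10 mol %), dry MeOH, 40 °C; then evaporate, PhMe, 60 °C
Reagents that add atoms: methanol, CO
Why: Acid-catalysed transetherification of a vinylogous ester under thermodynamic control, in which MeOH adds to the protonated enone and displaces ethanol to give ketone 12, which can lose MeOH toward either α-carbon (both lie between the two carbonyl carbons of the cyclobutane-1,3-dione skeleton) and should settle on the tetrasubstituted, arm-bearing C2=C3 enol ether, while the ring B methyl enol ethers can only exchange with the same alcohol.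

Step 7
Reactants: 14 2-bromo-1,1-dimethoxypropane
Product: 16 1-methoxyprop-1-yne, via bromo enol ether 15 (not isolated)
Conditions: NaNH2 (2.1 equiv), liquid NH3, −33 °C; aqueous quench, distillation
Reagents that add atoms: none
Why: Twofold base-induced elimination of an α-bromo acetal (loss of methanol, then of HBr), the classical preparation of 1-alkoxyalkynes, which should deliver the volatile ynol ether by distillation.

Step 8
Reactants: 13 the 2-substituted 3-methoxycyclobutenone; 16 1-methoxyprop-1-yne
Product: 21 4-[(5-acetyl-2,4-dimethoxy-3,3-dimethyl-6-oxocyclohexa-1,4-dien-1-yl)methyl]-3,5-dimethoxy-2-methylphenol, via vinylketene 17 (not isolated), via vinylcyclobutenone 18 (not isolated), via dienylketene 19 (not isolated), via cyclohexadienone 20 (not isolated)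
Conditions: 16 (3 equiv), PhMe (0.1 M), 100 °C, sealed tube, argon
Reagents that add atoms: none
Why: Heating should open 13 by 4π electrocyclic cleavage of the C1–C4 bond to vinylketene 17, whose ketene C=C adds 16 in a [2+2] cycloaddition with the methyl-bearing alkyne carbon bonding to the ketene carbonyl carbon and the methoxy-bearing carbon to the arm-bearing carbon, giving 18. A second 4π opening leads to dienylketene 19, and ring A closes by thermal 6π electrocyclisation between the ketene carbon and the CH2 terminus to give dienone 20, which tautomerises to phenol 21. This is the Danheiser benzannulation, the closest known type being the reaction of cyclobutenones with alkoxyalkynes to give resorcinol monoethers. No stereocentre is formed in 21, and that of 18 is lost on ring opening. Only regiocontrol is needed: the polarisation of the ynol ether puts CH3 ortho and OCH3 meta to the new OH, and the arm on C2 of 13 (secured in step 6) puts the CH2 para to the OH with the ring-derived OCH3 beside it. Ring B has no OH to quench the ketenes, and a methoxyalkyne, having no β-hydrogen, cannot fragment by a retro-ene path at this temperature.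

Step 9
Reactants: 21 the pentasubstituted phenol
Product: 22 1-{2-hydroxy-4,6-dimethoxy-3-methyl-5-[(5-acetyl-2,4-dimethoxy-3,3-dimethyl-6-oxocyclohexa-1,4-dien-1-yl)methyl]phenyl}butan-1-one
Conditions: butanoyl chloride (1.2 equiv), TiCl4 (2 equiv), CH2Cl2, −40 → 0 °C
Reagents that add atoms: butanoyl chloride, CCCC(Cl)=O
Why: Friedel–Crafts acylation through the titanium phenoxide should occur at the single unsubstituted carbon of a very electron-rich phloroglucinol-type ring (ortho to the OH), ring B offering no nucleophilic carbon.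

Step 10
Reactants: 22 the aryl ketone
Product: 23 2-acetyl-6-[(3-butanoyl-2,4-dihydroxy-6-methoxy-5-methylphenyl)methyl]-3,5-dihydroxy-4,4-dimethylcyclohexa-2,5-dien-1-one (target)
Conditions: BCl3 (6 equiv), CH2Cl2, −78 → 0 °C; aqueous work-up
Reagents that add atoms: none
Why: Lewis-acid demethylation, in which boron chelated between the aryl ketone and its ortho-methoxy oxygen lets chloride remove that methyl group and the two vinylogous methyl esters of ring B are cleaved likewise through carbonyl-bound boron, whereas the C4 methoxy group of ring A has no carbonyl neighbour and should survive at or below 0 °C.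

**Compound list**

1 | 1-(2,4,6-trihydroxyphenyl)ethanone | CC(=O)c1c(O)cc(O)cc1O | starting material
2 | 1-(2,4,6-trihydroxy-3-methylphenyl)ethanone | CC(=O)c1c(O)cc(O)c(C)c1O | intermediate
3 | 2-acetyl-3,5-dihydroxy-4,4-dimethylcyclohexa-2,5-dien-1-one | CC(=O)C1=C(O)C(C)(C)C(O)=CC1=O | intermediate
4 | tert-butyl acrylate | C=CC(=O)OC(C)(C)C | starting material
5 | tert-butyl 3-(5-acetyl-2,4-dihydroxy-3,3-dimethyl-6-oxocyclohexa-1,4-dien-1-yl)propanoate | CC(=O)C1=C(O)C(C)(C)C(O)=C(CCC(=O)OC(C)(C)C)C1=O | intermediate
6 | tert-butyl 3-(5-acetyl-2,4-dimethoxy-3,3-dimethyl-6-oxocyclohexa-1,4-dien-1-yl)propanoate | CC(=O)C1=C(OC)C(C)(C)C(OC)=C(CCC(=O)OC(C)(C)C)C1=O | intermediate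
7 | 3-(5-acetyl-2,4-dimethoxy-3,3-dimethyl-6-oxocyclohexa-1,4-dien-1-yl)propanoic acid | CC(=O)C1=C(OC)C(C)(C)C(OC)=C(CCC(=O)O)C1=O | intermediate
8 | ethoxyacetylene | C#COCC | starting material
9 | 3-(5-acetyl-2,4-dimethoxy-3,3-dimethyl-6-oxocyclohexa-1,4-dien-1-yl)propanoyl chloride | CC(=O)C1=C(OC)C(C)(C)C(OC)=C(CCC(Cl)=O)C1=O | intermediate
10 | 3-(5-acetyl-2,4-dimethoxy-3,3-dimethyl-6-oxocyclohexa-1,4-dien-1-yl)prop-1-en-1-one (alkylketene) | CC(=O)C1=C(OC)C(C)(C)C(OC)=C(CC=C=O)C1=O | intermediate
11 | 4-[(5-acetyl-2,4-dimethoxy-3,3-dimethyl-6-oxocyclohexa-1,4-dien-1-yl)methyl]-3-ethoxycyclobut-2-en-1-one (racemic) | CCOC1=CC(=O)C1CC1=C(OC)C(C)(C)C(OC)=C(C(C)=O)C1=O | intermediate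
12 | 2-[(5-acetyl-2,4-dimethoxy-3,3-dimethyl-6-oxocyclohexa-1,4-dien-1-yl)methyl]-3,3-dimethoxycyclobutan-1-one (racemic) | COC1(OC)CC(=O)C1CC1=C(OC)C(C)(C)C(OC)=C(C(C)=O)C1=O | intermediate
13 | 2-[(5-acetyl-2,4-dimethoxy-3,3-dimethyl-6-oxocyclohexa-1,4-dien-1-yl)methyl]-3-methoxycyclobut-2-en-1-one | COC1=C(CC2=C(OC)C(C)(C)C(OC)=C(C(C)=O)C2=O)C(=O)C1 | intermediate
14 | 2-bromo-1,1-dimethoxypropane | CC(Br)C(OC)OC | starting material
15 | 2-bromo-1-methoxyprop-1-ene (E/Z mixture) | COC=C(C)Br | intermediate
16 | 1-methoxyprop-1-yne | CC#COC | intermediate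
17 | 2-[(5-acetyl-2,4-dimethoxy-3,3-dimethyl-6-oxocyclohexa-1,4-dien-1-yl)methyl]-3-methoxybuta-1,3-dien-1-one (vinylketene) | C=C(OC)C(CC1=C(OC)C(C)(C)C(OC)=C(C(C)=O)C1=O)=C=O | intermediate
18 | 4-[(5-acetyl-2,4-dimethoxy-3,3-dimethyl-6-oxocyclohexa-1,4-dien-1-yl)methyl]-3-methoxy-4-(1-methoxyethenyl)-2-methylcyclobut-2-en-1-one (racemic) | O=C1C(C)=C(OC)C1(CC2=C(OC)C(C)(C)C(OC)=C(C(C)=O)C2=O)C(OC)=C | intermediate
19 | 4-[(5-acetyl-2,4-dimethoxy-3,3-dimethyl-6-oxocyclohexa-1,4-dien-1-yl)methyl]-3,5-dimethoxy-2-methylhexa-1,3,5-trien-1-one (dienylketene, ketene and vinyl groups cis) | O=C=C(C)/C(OC)=C(\C(OC)=C)CC1=C(OC)C(C)(C)C(OC)=C(C(C)=O)C1=O | intermediate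
20 | 4-[(5-acetyl-2,4-dimethoxy-3,3-dimethyl-6-oxocyclohexa-1,4-dien-1-yl)methyl]-3,5-dimethoxy-2-methylcyclohexa-2,4-dien-1-one | O=C1CC(OC)=C(CC2=C(OC)C(C)(C)C(OC)=C(C(C)=O)C2=O)C(OC)=C1C | intermediate
21 | 4-[(5-acetyl-2,4-dimethoxy-3,3-dimethyl-6-oxocyclohexa-1,4-dien-1-yl)methyl]-3,5-dimethoxy-2-methylphenol | COc1cc(O)c(C)c(OC)c1CC1=C(OC)C(C)(C)C(OC)=C(C(C)=O)C1=O | intermediate
22 | 1-{2-hydroxy-4,6-dimethoxy-3-methyl-5-[(5-acetyl-2,4-dimethoxy-3,3-dimethyl-6-oxocyclohexa-1,4-dien-1-yl)methyl]phenyl}butan-1-one | CCCC(=O)c1c(O)c(C)c(OC)c(CC2=C(OC)C(C)(C)C(OC)=C(C(C)=O)C2=O)c1OC | intermediate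
23 | 2-acetyl-6-[(3-butanoyl-2,4-dihydroxy-6-methoxy-5-methylphenyl)methyl]-3,5-dihydroxy-4,4-dimethylcyclohexa-2,5-dien-1-one | CCCC(=O)c1c(O)c(C)c(OC)c(CC2=C(O)C(C)(C)C(O)=C(C(C)=O)C2=O)c1O | target

**Step count**

Total: 10 steps. Longest linear sequence: 9 steps (steps 1–6 and 8–10); step 7 supplies the alkyne.

**Steps most likely to fail**

Step 6. The equilibration may stall with part of the material keeping the arm on the sp3 carbon, or methanol may cleave the strained ring of the intermediate ketone. Any 4-substituted isomer carried into step 8 would give a regioisomeric arene. The fallback sets out from 11 and gives up the equilibration for an O-alkylation whose regiochemistry is fixed by symmetry. Dilute aqueous HCl in THF should hydrolyse all three enol ethers to 2-acetyl-3,5-dihydroxy-6-[(2-hydroxy-4-oxocyclobut-1-en-1-yl)methyl]-4,4-dimethylcyclohexa-2,5-dien-1-one F1. Its four-membered 1,3-dione enolises toward the arm-bearing carbon and has two equivalent oxygens. Treatment with TMSCHN2 in PhMe/MeOH should then methylate the cyclobutenol and both ring B enols at once, and the route is rejoined at 13.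

Step 5. The monoalkylketene may dimerise, or the acid chloride or ketene may acylate a neighbouring ring B oxygen with loss of a methyl group, closing an enol lactone before ethoxyacetylene is captured. The fallback sets out from 3 and avoids ketene chemistry next to ring B. A Mannich reaction of 3 with dimethyl(methylidene)ammonium iodide should give 2-acetyl-6-[(dimethylamino)methyl]-3,5-dihydroxy-4,4-dimethylcyclohexa-2,5-dien-1-one F2. Separately, 3-ethoxycyclobut-2-en-1-one (purchasable, or from 8 and ketene) is hydrolysed with dilute HCl to 3-hydroxycyclobut-2-en-1-one F3. Heating F2 with F3 in dioxane should expel dimethylamine, and the methylene triketone so released should be captured at C2 of F3 to give the same tetracarbonyl compound F1. F1 is methylated with TMSCHN2 as above, and the route is rejoined at 13.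

Step 8. The donor-substituted cyclobutenone may open too slowly, or the vinylketene may acylate the product phenol or a ring B oxygen instead of adding the alkyne. The fallback sets out from 3 and builds the CH2 bridge onto a finished ring A. 2-Methylphloroglucinol is butanoylated (butanoyl chloride, AlCl3) to 1-(2,4,6-trihydroxy-3-methylphenyl)butan-1-one F4. Methylation of its non-chelated para OH (Me2SO4, K2CO3, acetone, 1 equiv) should give 1-(2,6-dihydroxy-4-methoxy-3-methylphenyl)butan-1-one (aspidinol) F5. Condensation of 3, F5 and aqueous formaldehyde in dilute KOH should then join the two rings at the only free aromatic carbon of F5, and the route comes back directly at 23.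

**Further compounds**

F1 | step 6 | 2-acetyl-3,5-dihydroxy-6-[(2-hydroxy-4-oxocyclobut-1-en-1-yl)methyl]-4,4-dimethylcyclohexa-2,5-dien-1-one | CC(=O)C1=C(O)C(C)(C)C(O)=C(CC2=C(O)CC2=O)C1=O
F2 | step 5 | 2-acetyl-6-[(dimethylamino)methyl]-3,5-dihydroxy-4,4-dimethylcyclohexa-2,5-dien-1-one | CC(=O)C1=C(O)C(C)(C)C(O)=C(CN(C)C)C1=O
F3 | step 5 | 3-hydroxycyclobut-2-en-1-one | OC1=CC(=O)C1
F4 | step 8 | 1-(2,4,6-trihydroxy-3-methylphenyl)butan-1-one | CCCC(=O)c1c(O)cc(O)c(C)c1O
F5 | step 8 | 1-(2,6-dihydroxy-4-methoxy-3-methylphenyl)butan-1-one | CCCC(=O)c1c(O)cc(OC)c(C)c1O
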